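**Strategy**

Ring C is disconnected at C3–C4 and O1–C8a. The key step exploits the cis-vicinal O1–C2/C3–OH pair of the pyran ring: drawn as a trans-2-benzyloxy-3-aryloxirane, C3 is an acetal-type electrophile and the oxirane oxygen, already on C2, is the future O1. A ring A benzylic Grignard reagent with an ortho fluorine (nucleophilic C4, electrophilic C8a) opens the oxirane at C3 with inversion, and the released C2 alkoxide displaces fluoride in the same flask, closing ring C with both stereocentres set. Position 7 is carried as a MOM ether for late galloylation; every other hydroxyl is a benzyl ether removed in the last step.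

Key step: step 9

Remark: flavan numbering (O1, C2, C3, C4, C4a, C5 to C8, C8a) is used for the ring atoms; compounds 1, 5 and 17 are taken as purchasable.

**Route**

Step 1
Reactants: 1 3,4,5-tris(benzyloxy)benzaldehyde
Product: 2 1,2,3-tris(benzyloxy)-5-[(E)-2-iodoethenyl]benzene
Conditions: CrCl2, CHI3, THF, 0 °C → rt
Reagents that add atoms: iodoform, IC(I)I
Why: Takai olefination: the geminal dichromium species formed from CHI3 and divalent chromium should add to the aldehyde and eliminate to the (E)-vinyl iodide, the anti arrangement of aryl and iodine in the elimination setting the geometry, and benzyl ethers are inert to CrCl2.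

Step 2
Reactants: 2 1,2,3-tris(benzyloxy)-5-[(E)-2-iodoethenyl]benzene
Product: 3 1,2,3-tris(benzyloxy)-5-[(E)-2-(benzyloxy)ethenyl]benzene
Conditions: CuI (10 mol %), 3,4,7,8-tetramethyl-1,10-phenanthroline (20 mol %), Cs2CO3, BnOH, toluene, 80 °C
Reagents that add atoms: benzyl alcohol, OCc1ccccc1
Why: Ullmann-type CuI/phenanthroline-catalysed C–O coupling of a vinyl iodide with a primary alcohol should proceed with retention of alkene geometry to give the (E)-enol ether, and the E iodide resists loss of HI because its vinylic hydrogen is cis to iodine.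

Step 3
Reactants: 3 1,2,3-tris(benzyloxy)-5-[(E)-2-(benzyloxy)ethenyl]benzene
Product: 4 (2S,3R)-2-(benzyloxy)-3-[3,4,5-tris(benzyloxy)phenyl]oxirane
Conditions: D-fructose-derived Shi ketone (30 mol %), Oxone (2KHSO5·KHSO4·K2SO4), K2CO3, Bu4NHSO4, MeCN/CH2(OMe)2/aq. Na2B4O7 buffer, −10 → 0 °C; cold extraction, used crude
Reagents that add atoms: potassium peroxymonosulfate (active component of Oxone), [K+].[O-]S(=O)(=O)OO
Why: Shi epoxidation: the chiral dioxirane should transfer oxygen to the trans enol ether through a spiro transition state on the same face as for trans-β-methylstyrene (which gives the (R,R)-oxide), making the benzylic carbon R and the acetal carbon S, while the basic buffer protects the acid-labile epoxy ether as in biphasic Oxone/acetone epoxidations of glycals.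

Step 4
Reactants: 5 5-fluorobenzene-1,3-diol
Product: 7 2-fluoro-4,6-dihydroxybenzaldehyde, via aryl iminium chloride 6 (not isolated)
Conditions: POCl3, DMF, MeCN, 0 °C → rt; then H2O, 50 °C
Reagents that add atoms: N,N-dimethylformamide, CN(C)C=O; water, O
Why: Vilsmeier–Haack formylation should occur para to one hydroxyl and ortho to the other (as orcinol gives orcylaldehyde) and not between the two hydroxyls, and hydrolysis of iminium salt 6 releases the aldehyde.

Step 5
Reactants: 7 2-fluoro-4,6-dihydroxybenzaldehyde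
Product: 8 2-fluoro-6-hydroxy-4-(methoxymethoxy)benzaldehyde
Conditions: MOMCl (1.05 equiv), i-Pr2NEt, CH2Cl2, 0 °C
Reagents that add atoms: chloromethyl methyl ether, COCCl
Why: O-alkylation should take place only at the para 4-OH because the 6-OH is held in a hydrogen bond to the formyl group, the usual selectivity of 2,4-dihydroxybenzaldehydes.

Step 6
Reactants: 8 2-fluoro-6-hydroxy-4-(methoxymethoxy)benzaldehyde
Product: 9 2-(benzyloxy)-6-fluoro-4-(methoxymethoxy)benzaldehyde
Conditions: BnBr, K2CO3, DMF, 60 °C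
Reagents that add atoms: benzyl bromide, BrCc1ccccc1
Why: Williamson etherification of the remaining chelated phenol under carbonate/DMF forcing conditions should leave the MOM ether and the aryl fluoride untouched.

Step 7
Reactants: 9 2-(benzyloxy)-6-fluoro-4-(methoxymethoxy)benzaldehyde
Product: 10 [2-(benzyloxy)-6-fluoro-4-(methoxymethoxy)phenyl]methanol
Conditions: NaBH4, MeOH/THF, 0 °C
Reagents that add atoms: none
Why: Borohydride reduction of the aryl aldehyde gives the benzylic alcohol, and no other reducible group is present.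

Step 8
Reactants: 10 [2-(benzyloxy)-6-fluoro-4-(methoxymethoxy)phenyl]methanol
Product: 12 1-(benzyloxy)-2-(chloromethyl)-3-fluoro-5-(methoxymethoxy)benzene, via benzylic mesylate 11 (not isolated)
Conditions: MsCl, Et3N, LiCl, CH2Cl2/THF, 0 °C → rt; used without chromatography
Reagents that add atoms: lithium chloride, [Li+].[Cl-]
Why: Mesylation followed by in situ SN2 displacement by chloride, fast for this electron-rich benzylic mesylate, runs under basic conditions that spare the MOM ether.

Step 9
Reactants: 12 1-(benzyloxy)-2-(chloromethyl)-3-fluoro-5-(methoxymethoxy)benzene; 4 (2S,3R)-2-(benzyloxy)-3-[3,4,5-tris(benzyloxy)phenyl]oxirane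
Product: 15 (2R,3R)-3,5-bis(benzyloxy)-7-(methoxymethoxy)-2-[3,4,5-tris(benzyloxy)phenyl]chromane, via benzylic Grignard reagent 13 (not isolated), via ring-opened magnesium alkoxide 14 (not isolated)
Conditions: Mg, 2-MeTHF, 0 °C; CuI (10 mol %), then 4 in THF, −40 → 0 °C; then KOt-Bu, DMF, 60 °C
Reagents that add atoms: none
Why: Mg inserts into the benzylic C–Cl bond of 12 to give 13, whose copper-catalysed SN2 attack through C4 on the acetal carbon C3 of oxirane 4, anti to the breaking C–O bond and driven by release of ring strain, forms C3–C4 and frees the C2 alkoxide 14; after exchange to the potassium alkoxide in DMF this oxygen adds to C8a and expels fluoride by addition–elimination through a Meisenheimer adduct, forming O1–C8a. The closest known reaction types are the anti opening of 1,2-anhydro sugars (cyclic 2-alkoxyoxiranes) at the anomeric carbon by Grignard/copper reagents and the alkoxide SNAr closure of fluoroarenes to chromans, here run back to back in one flask as a formal [3+3] annulation. Ring C closes in a 6-exo-trig mode, the attacked aromatic carbon carrying the exocyclic C–F bond. C2 (R) comes unchanged from the Shi epoxide because no bond to it is touched, and C3 (R) arises by inversion at the (S)-acetal carbon, so the trans-oxirane maps onto the 2,3-cis flavan. The step needs attack at the acetal rather than the benzylic oxirane carbon, secured by the alkoxy group that makes C3 the far better SN2 site, and closure through O1 alone, secured because the C3 oxygen is already a benzyl ether so that no 5-exo dihydrobenzofuran can form; the two alkoxy groups of ring A are meta to C8a and do not deactivate it.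

Step 10
Reactants: 15 (2R,3R)-3,5-bis(benzyloxy)-7-(methoxymethoxy)-2-[3,4,5-tris(benzyloxy)phenyl]chromane
Product: 16 (2R,3R)-3,5-bis(benzyloxy)-2-[3,4,5-tris(benzyloxy)phenyl]chroman-7-ol
Conditions: HCl (conc., cat.), MeOH/THF, 50 °C
Reagents that add atoms: none
Why: Acid-catalysed acetal exchange with methanol should remove the phenolic MOM group as dimethoxymethane, while the benzyl ethers and the fully O-protected chroman ring are stable to dilute methanolic acid.

Step 11
Reactants: 16 (2R,3R)-3,5-bis(benzyloxy)-2-[3,4,5-tris(benzyloxy)phenyl]chroman-7-ol; 17 3,4,5-tris(benzyloxy)benzoic acid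
Product: 18 (2R,3R)-3,5-bis(benzyloxy)-2-[3,4,5-tris(benzyloxy)phenyl]chroman-7-yl 3,4,5-tris(benzyloxy)benzoate
Conditions: EDC·HCl, DMAP (cat.), CH2Cl2, rt
Reagents that add atoms: none
Why: Steglich esterification should acylate the only free hydroxyl, the 7-phenol, since O3 and O5 are benzyl ethers.

Step 12
Reactants: 18 (2R,3R)-3,5-bis(benzyloxy)-2-[3,4,5-tris(benzyloxy)phenyl]chroman-7-yl 3,4,5-tris(benzyloxy)benzoate
Product: 19 epigallocatechin 7-O-gallate
Conditions: H2 (1 atm), Pd(OH)2/C, THF/MeOH, rt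
Reagents that add atoms: none
Why: Hydrogenolysis over Pd(OH)2/C should cleave all eight benzyl ethers (seven aryl, one alkyl) to toluene while the aryl ester and the chroman C2–O1 bond remain, as is usual for perbenzylated catechin gallates, and no stereocentre is touched.

**Compound list**

1 | 3,4,5-tris(benzyloxy)benzaldehyde | O=Cc1cc(OCc2ccccc2)c(OCc2ccccc2)c(OCc2ccccc2)c1 | starting material
2 | 1,2,3-tris(benzyloxy)-5-[(E)-2-iodoethenyl]benzene | I/C=C/c1cc(OCc2ccccc2)c(OCc2ccccc2)c(OCc2ccccc2)c1 | intermediate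
3 | 1,2,3-tris(benzyloxy)-5-[(E)-2-(benzyloxy)ethenyl]benzene | c1ccccc1CO/C=C/c1cc(OCc2ccccc2)c(OCc2ccccc2)c(OCc2ccccc2)c1 | intermediate
4 | (2S,3R)-2-(benzyloxy)-3-[3,4,5-tris(benzyloxy)phenyl]oxirane (trans) | c1ccccc1CO[C@H]1O[C@@H]1c1cc(OCc2ccccc2)c(OCc2ccccc2)c(OCc2ccccc2)c1 | intermediate
5 | 5-fluorobenzene-1,3-diol (5-fluororesorcinol) | Oc1cc(O)cc(F)c1 | starting material
6 | N-[(2-fluoro-4,6-dihydroxyphenyl)methylidene]-N-methylmethanaminium chloride (aryl iminium chloride, formed in the flask) | C[N+](C)=Cc1c(O)cc(O)cc1F.[Cl-] | intermediate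
7 | 2-fluoro-4,6-dihydroxybenzaldehyde | O=Cc1c(F)cc(O)cc1O | intermediate
8 | 2-fluoro-6-hydroxy-4-(methoxymethoxy)benzaldehyde | O=Cc1c(F)cc(OCOC)cc1O | intermediate
9 | 2-(benzyloxy)-6-fluoro-4-(methoxymethoxy)benzaldehyde | O=Cc1c(F)cc(OCOC)cc1OCc1ccccc1 | intermediate
10 | [2-(benzyloxy)-6-fluoro-4-(methoxymethoxy)phenyl]methanol | OCc1c(F)cc(OCOC)cc1OCc1ccccc1 | intermediate
11 | [2-(benzyloxy)-6-fluoro-4-(methoxymethoxy)phenyl]methyl methanesulfonate (formed in the flask) | CS(=O)(=O)OCc1c(F)cc(OCOC)cc1OCc1ccccc1 | intermediate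
12 | 1-(benzyloxy)-2-(chloromethyl)-3-fluoro-5-(methoxymethoxy)benzene | ClCc1c(F)cc(OCOC)cc1OCc1ccccc1 | intermediate
13 | [2-(benzyloxy)-6-fluoro-4-(methoxymethoxy)benzyl]magnesium chloride (formed in the flask) | Cl[Mg]Cc1c(F)cc(OCOC)cc1OCc1ccccc1 | intermediate
14 | chloromagnesium (1R,2R)-2-(benzyloxy)-3-[2-(benzyloxy)-6-fluoro-4-(methoxymethoxy)phenyl]-1-[3,4,5-tris(benzyloxy)phenyl]propan-1-olate (formed in the flask) | Cl[Mg]O[C@H](c1cc(OCc2ccccc2)c(OCc2ccccc2)c(OCc2ccccc2)c1)[C@H](OCc1ccccc1)Cc1c(F)cc(OCOC)cc1OCc1ccccc1 | intermediate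
15 | (2R,3R)-3,5-bis(benzyloxy)-7-(methoxymethoxy)-2-[3,4,5-tris(benzyloxy)phenyl]chromane | COCOc1cc(OCc2ccccc2)c2c(c1)O[C@H](c1cc(OCc3ccccc3)c(OCc3ccccc3)c(OCc3ccccc3)c1)[C@H](OCc1ccccc1)C2 | intermediate
16 | (2R,3R)-3,5-bis(benzyloxy)-2-[3,4,5-tris(benzyloxy)phenyl]chroman-7-ol | Oc1cc(OCc2ccccc2)c2c(c1)O[C@H](c1cc(OCc3ccccc3)c(OCc3ccccc3)c(OCc3ccccc3)c1)[C@H](OCc1ccccc1)C2 | intermediate
17 | 3,4,5-tris(benzyloxy)benzoic acid | OC(=O)c1cc(OCc2ccccc2)c(OCc2ccccc2)c(OCc2ccccc2)c1 | starting material
18 | (2R,3R)-3,5-bis(benzyloxy)-2-[3,4,5-tris(benzyloxy)phenyl]chroman-7-yl 3,4,5-tris(benzyloxy)benzoate | O=C(Oc1cc(OCc2ccccc2)c2c(c1)O[C@H](c1cc(OCc3ccccc3)c(OCc3ccccc3)c(OCc3ccccc3)c1)[C@H](OCc1ccccc1)C2)c1cc(OCc2ccccc2)c(OCc2ccccc2)c(OCc2ccccc2)c1 | intermediate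
19 | epigallocatechin 7-O-gallate, (2R,3R)-3,5-dihydroxy-2-(3,4,5-trihydroxyphenyl)chroman-7-yl 3,4,5-trihydroxybenzoate | O=C(Oc1cc(O)c2c(c1)O[C@H](c1cc(O)c(O)c(O)c1)[C@H](O)C2)c1cc(O)c(O)c(O)c1 | target

**Totals**

Total step count: 12. Longest linear sequence: 9 steps (5 → 19, steps 4 to 12).

**Steps most likely to fail**

1. Step 9 (key step). What may go wrong: Wurtz-type homocoupling while the electron-rich benzylic Grignard reagent forms; magnesium-halide-induced ionisation or alkoxy shift of the epoxy ether before the C–C bond is made, which would erode the configuration at C3; attack at the benzylic instead of the acetal oxirane carbon; slow displacement of fluoride. Fallback (polarity of the C3–C4 bond reversed, the two bonds made in separate steps): it sets out from 12 and comes back at 15. The sodium enolate of (4S)-4-benzyl-3-(benzyloxyacetyl)-1,3-oxazolidin-2-one (NaN(SiMe3)2, THF, −78 °C) would be alkylated by 12 in the presence of NaI, the electrophile entering anti to the benzyl group of the auxiliary (auxiliary-controlled glycolate alkylation), to give (4S)-4-benzyl-3-[(2R)-2-(benzyloxy)-3-[2-(benzyloxy)-6-fluoro-4-(methoxymethoxy)phenyl]propanoyl]-1,3-oxazolidin-2-one F1. LiBH4 (THF/MeOH, 0 °C) would cleave the auxiliary to (2R)-2-(benzyloxy)-3-[2-(benzyloxy)-6-fluoro-4-(methoxymethoxy)phenyl]propan-1-ol F2, and Dess–Martin periodinane (CH2Cl2, NaHCO3) would give (2R)-2-(benzyloxy)-3-[2-(benzyloxy)-6-fluoro-4-(methoxymethoxy)phenyl]propanal F3. Addition of [3,4,5-tris(benzyloxy)phenyl]magnesium bromide F4 (from 5-bromo-1,2,3-tris(benzyloxy)benzene and Mg in THF) under chelation control (MgBr2·OEt2, CH2Cl2, −78 °C, magnesium bridging the aldehyde and α-benzyloxy oxygens) should give the syn alcohol (1R,2R)-2-(benzyloxy)-3-[2-(benzyloxy)-6-fluoro-4-(methoxymethoxy)phenyl]-1-[3,4,5-tris(benzyloxy)phenyl]propan-1-ol F5, the protonated form of 14. KOt-Bu in DMF at 60 °C would then close ring C by the same fluoride displacement and give 15.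

2. Step 3. What may go wrong: hydrolytic opening of the acid-labile epoxy ether in the aqueous medium, or lower facial selectivity for an enol ether than for a simple trans-styrene. Fallback (enantiopurity by resolution instead of catalyst control): it sets out from 3 and comes back at 15. Epoxidation of 3 with anhydrous dimethyldioxirane in acetone (−40 → 0 °C, evaporation only) would give the racemic trans-epoxy ether, that is 4 together with its enantiomer (2R,3S)-2-(benzyloxy)-3-[3,4,5-tris(benzyloxy)phenyl]oxirane F6. Step 9 run on this material would pass through the racemic alkoxide (14 and its enantiomer, chloromagnesium (1S,2S)-2-(benzyloxy)-3-[2-(benzyloxy)-6-fluoro-4-(methoxymethoxy)phenyl]-1-[3,4,5-tris(benzyloxy)phenyl]propan-1-olate F7) to the racemic cis-flavan (15 and its enantiomer (2S,3S)-3,5-bis(benzyloxy)-7-(methoxymethoxy)-2-[3,4,5-tris(benzyloxy)phenyl]chromane F8), because the opening is stereospecific. The enantiomers would be separated by preparative chromatography on a chiral stationary phase (amylose tris(3,5-dimethylphenylcarbamate), supercritical CO2/alcohol) to return 15.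

3. Step 2. What may go wrong: stalling of the copper-catalysed C–O coupling, or partial E/Z isomerisation at 80 °C that would leak into the 2,3-trans flavan series. Fallback (olefination instead of cross-coupling): it sets out from 1 and comes back at 3. Lithiated (benzyloxymethyl)diphenylphosphine oxide (LiN(i-Pr)2, THF, −78 °C) would add to 1 (Horner–Wittig addition) to give two diastereomeric β-hydroxy phosphine oxides. The diastereomer rel-(1R,2S)-2-(benzyloxy)-2-(diphenylphosphoryl)-1-[3,4,5-tris(benzyloxy)phenyl]ethan-1-ol F9 would be separated by crystallisation or chromatography and treated with NaH in DMF, where stereospecific syn elimination of diphenylphosphinate should give 3 as the pure E isomer.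

**Further compounds**

F1 | step 9 | (4S)-4-benzyl-3-[(2R)-2-(benzyloxy)-3-[2-(benzyloxy)-6-fluoro-4-(methoxymethoxy)phenyl]propanoyl]-1,3-oxazolidin-2-one | O=C([C@H](OCc1ccccc1)Cc1c(F)cc(OCOC)cc1OCc1ccccc1)N1[C@@H](Cc2ccccc2)COC1=O
F2 | step 9 | (2R)-2-(benzyloxy)-3-[2-(benzyloxy)-6-fluoro-4-(methoxymethoxy)phenyl]propan-1-ol | OC[C@H](OCc1ccccc1)Cc1c(F)cc(OCOC)cc1OCc1ccccc1
F3 | step 9 | (2R)-2-(benzyloxy)-3-[2-(benzyloxy)-6-fluoro-4-(methoxymethoxy)phenyl]propanal | O=C[C@H](OCc1ccccc1)Cc1c(F)cc(OCOC)cc1OCc1ccccc1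
F4 | step 9 | [3,4,5-tris(benzyloxy)phenyl]magnesium bromide | Br[Mg]c1cc(OCc2ccccc2)c(OCc2ccccc2)c(OCc2ccccc2)c1
F5 | step 9 | (1R,2R)-2-(benzyloxy)-3-[2-(benzyloxy)-6-fluoro-4-(methoxymethoxy)phenyl]-1-[3,4,5-tris(benzyloxy)phenyl]propan-1-ol | O[C@H](c1cc(OCc2ccccc2)c(OCc2ccccc2)c(OCc2ccccc2)c1)[C@H](OCc1ccccc1)Cc1c(F)cc(OCOC)cc1OCc1ccccc1
F6 | step 3 | (2R,3S)-2-(benzyloxy)-3-[3,4,5-tris(benzyloxy)phenyl]oxirane (enantiomer of 4) | c1ccccc1CO[C@@H]1O[C@H]1c1cc(OCc2ccccc2)c(OCc2ccccc2)c(OCc2ccccc2)c1
F7 | step 3 | chloromagnesium (1S,2S)-2-(benzyloxy)-3-[2-(benzyloxy)-6-fluoro-4-(methoxymethoxy)phenyl]-1-[3,4,5-tris(benzyloxy)phenyl]propan-1-olate (enantiomer of 14) | Cl[Mg]O[C@@H](c1cc(OCc2ccccc2)c(OCc2ccccc2)c(OCc2ccccc2)c1)[C@@H](OCc1ccccc1)Cc1c(F)cc(OCOC)cc1OCc1ccccc1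
F8 | step 3 | (2S,3S)-3,5-bis(benzyloxy)-7-(methoxymethoxy)-2-[3,4,5-tris(benzyloxy)phenyl]chromane (enantiomer of 15) | COCOc1cc(OCc2ccccc2)c2c(c1)O[C@@H](c1cc(OCc3ccccc3)c(OCc3ccccc3)c(OCc3ccccc3)c1)[C@@H](OCc1ccccc1)C2
F9 | step 2 | rel-(1R,2S)-2-(benzyloxy)-2-(diphenylphosphoryl)-1-[3,4,5-tris(benzyloxy)phenyl]ethan-1-ol (racemic, one enantiomer drawn) | O[C@H](c1cc(OCc2ccccc2)c(OCc2ccccc2)c(OCc2ccccc2)c1)[C@@H](OCc1ccccc1)P(=O)(c1ccccc1)c1ccccc1
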